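**Plan**

- Cuts: (a) the ester C7–O–C(=O) between the two halves; (b) in the seven-membered lactone, the ring alkene (metathesis) and the O–CH2 bond (carboxylate alkylation); (c) C3–C4 and C1–C2 of ring A ([4+2]); (d) in the ring-B acid, the acrylate C=C (Horner–Wadsworth–Emmons), C3'–CH2OH (Stille), C1'–vinyl (conjugate addition) and the cyclohexenone ring (Michael/aldol).
- Enabling feature: in ring A the contiguous stereocentres C1 (carbinol carbon with OH and C7H2O), C2 (lactone C=O), C3 (lactone =CH) and C4 (isopropyl) leave only C5–C6 unsubstituted. Ring A is therefore the hydrogenated adduct of a C4=C5–C6=C1 diene, whose C1 already carries O and C7 as a Z-alkylidene cyclic carbonate, and a trans enal C2=C3.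
- Forward order: ring A by cycloaddition (step 7); C2 aldehyde masked, C5=C6 saturated, C3 arm turned into vinyl, carbonate opened; ring B built separately from (S)-cryptone; halves joined at C7–O; then C2 oxidised, alkylated with a 2-(bromomethyl)acrylate, the lactone ring closed last by metathesis, and global desilylation.
- Stereochemistry: C1–C4 all arise in step 7 (Z enol carbonate fixes C1, E alkene fixes C4, E enal makes C2/C3 trans, endo addition puts the C2 formyl cis to C7 and isopropyl, the (2R,5R)-imidazolidinone sets the absolute sense). C6' comes from enamine catalysis and C1' from anti conjugate addition. The ring-B acrylate geometry comes from the olefination, the lactone alkene geometry from the ring.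
- C2 is kept as an acetal until C7–O is acylated, because a free C7–OH would lactonise onto any cis C2 carboxyl derivative.

Key step: step 7

Remark on numbering: ring A is C1 (carbinol carbon), C2, C3, C4 (isopropyl carbon), C5, C6, with C7 the CH2O carbon on C1; ring B is C1' (carbon bearing the acrylate), C2'=C3' (C3' bears CH2O), C4', C5', C6' (isopropyl carbon). The target reads from its SMILES as (5aS,6R,9S,9aS) in the lactone half and (1'S,6'S) with an E acrylate in the ring-B half.

Assumption: ethyl 2-(diethoxyphosphoryl)acrylate 27 and tert-butyl 2-(bromomethyl)acrylate 38 are taken as purchasable; catalyst-bound species of catalytic cycles (iminium ions, organopalladium, ruthenium carbenes, vinylgold) are described in the Why lines and are not numbered.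

**Route**

Step 1
Reactants: 1 3-methylbut-1-yne
Product: 3 (E)-1-iodo-3-methylbut-1-ene, via alkenylzirconocene chloride 2 (not isolated)
Conditions: Cp2Zr(H)Cl, THF, rt; then I2, 0 °C
Reagents that add atoms: iodine, II
Why: Hydrozirconation adds Zr–H syn and at the terminal carbon of the alkyne, and iodinolysis of the C–Zr bond with retention should give the E-vinyl iodide.

Step 2
Reactants: 3 (E)-1-iodo-3-methylbut-1-ene; 4 prop-2-yn-1-ol
Product: 5 (E)-6-methylhept-4-en-2-yn-1-ol
Conditions: PdCl2(PPh3)2 (2 mol %), CuI (4 mol %), Et3N, THF, rt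
Reagents that add atoms: none
Why: Sonogashira coupling (oxidative addition to zerovalent palladium, copper acetylide transmetalation, reductive elimination) joins the vinyl iodide and the terminal alkyne with retention of the E geometry.

Step 3
Reactants: 5 (E)-6-methylhept-4-en-2-yn-1-ol; 6 di-tert-butyl dicarbonate
Product: 7 tert-butyl (E)-6-methylhept-4-en-2-yn-1-yl carbonate
Conditions: DMAP (10 mol %), Et3N, CH2Cl2, 0 °C to rt
Reagents that add atoms: none
Why: DMAP-catalysed acylation of the primary alcohol by the dicarbonate gives the tert-butyl carbonate needed for the cyclisation.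

Step 4
Reactants: 7 tert-butyl (E)-6-methylhept-4-en-2-yn-1-yl carbonate
Product: 8 (Z)-4-[(E)-4-methylpent-2-en-1-ylidene]-1,3-dioxolan-2-one
Conditions: Ph3PAuNTf2 (1 mol %), CH2Cl2, rt
Reagents that add atoms: none
Why: Gold-catalysed 5-exo-dig cyclisation of a propargylic tert-butyl carbonate, in which the carbonyl oxygen adds anti to the gold-activated alkyne, isobutene is lost and protodeauration with retention leaves the ring oxygen cis to the diene chain (Z).

Step 5
Reactants: 9 (Z)-but-2-ene-1,4-diol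
Product: 10 (Z)-4-[(tert-butyldimethylsilyl)oxy]but-2-en-1-ol
Conditions: NaH (1.0 equiv), THF, 0 °C; then TBSCl
Reagents that add atoms: tert-butyldimethylsilyl chloride, CC(C)(C)[Si](C)(C)Cl
Why: Monosilylation of the symmetrical diol through its poorly soluble monosodium alkoxide, which should react once with the silyl chloride.

Step 6
Reactants: 10 (Z)-4-[(tert-butyldimethylsilyl)oxy]but-2-en-1-ol
Product: 11 (E)-4-[(tert-butyldimethylsilyl)oxy]but-2-enal
Conditions: pyridinium chlorochromate [C5H5NH][CrO3Cl], CH2Cl2, rt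
Reagents that add atoms: none
Why: Chromate oxidation of the allylic alcohol, with the first-formed Z-enal expected to isomerise to the conjugated E-enal under the mildly acidic conditions.

Step 7
Reactants: 8 (Z)-4-[(E)-4-methylpent-2-en-1-ylidene]-1,3-dioxolan-2-one; 11 (E)-4-[(tert-butyldimethylsilyl)oxy]but-2-enal
Product: 12 (5S,6S,7R,8S)-7-{[(tert-butyldimethylsilyl)oxy]methyl}-2-oxo-8-(propan-2-yl)-1,3-dioxaspiro[4.5]dec-9-ene-6-carbaldehyde (ring A with C1 spiro carbonate; formyl on C2 cis to C7 and to the C4 isopropyl; CH2OTBS on C3 trans to formyl)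
Conditions: (2R,5R)-5-benzyl-2-tert-butyl-3-methylimidazolidin-4-one·CF3CO2H (20 mol %), CH3CN/H2O (95:5), −20 °C to rt
Reagents that add atoms: none
Why: Proposed new method: the amine salt condenses reversibly with 11 to an E-configured α,β-unsaturated iminium ion whose lowered LUMO should undergo a concerted, asynchronous normal-demand [4+2] cycloaddition with s-cis 8, and hydrolysis of the product iminium releases 12 and the catalyst; the closest known reaction type is the imidazolidinone-catalysed Diels–Alder reaction of enals with 1-acyloxybutadienes, which has not been run on an exocyclic 1,1-disubstituted enol-carbonate diene that creates a quaternary spiro centre. Ring A closes in one intermolecular suprafacial–suprafacial [4+2] event that forms C3–C4 and C1–C2 together. C1 is fixed by the Z enol-carbonate geometry (ring oxygen inside, C7 outside), C4 by the E geometry of the isopropyl-bearing alkene, the trans C2/C3 relation by the E-enal, C2 relative to C1 and C4 by the endo orientation of the iminium, and the absolute sense by the (5R)-benzyl group, which shields one iminium face so that the diene adds to the β-carbon from the face on which CH2OTBS, Cα and H run clockwise. The step needs ortho regioselectivity, endo selectivity and face selectivity: the enol oxygen on C1 puts the largest HOMO coefficient on C4, which bonds first to the iminium β-carbon while positive charge builds on the oxygen-stabilised C1, so the formyl carbon ends on C2; secondary overlap with the iminium π system favours endo; and the tert-butyl group enforces the single iminium geometry on which the benzyl shielding depends. The cyclic carbonate should tolerate the trifluoroacetate salt, which a silyl enol ether would not.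

Step 8
Reactants: 12 spiro-carbonate cyclohexene carbaldehyde
Product: 13 7-{[(tert-butyldimethylsilyl)oxy]methyl}-6-(dimethoxymethyl)-8-(propan-2-yl)-1,3-dioxaspiro[4.5]dec-9-en-2-one (dimethyl acetal of 12, spatial arrangement unchanged)
Conditions: MeOSiMe3, Me3SiOTf (5 mol %), CH2Cl2, −78 °C
Reagents that add atoms: methoxytrimethylsilane, CO[Si](C)(C)C
Why: Silyl-triflate-catalysed acetalisation (Noyori conditions) masks the hindered C2 aldehyde without touching the silyl ether or carbonate, so that C2 stays at a level that a later free C7–OH cannot acylate.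

Step 9
Reactants: 13 dimethyl acetal
Product: 14 7-{[(tert-butyldimethylsilyl)oxy]methyl}-6-(dimethoxymethyl)-8-(propan-2-yl)-1,3-dioxaspiro[4.5]decan-2-one (C5–C6 saturated)
Conditions: H2 (3 atm), Rh/Al2O3 (5 wt %), EtOAc, rt
Reagents that add atoms: none
Why: Heterogeneous catalytic hydrogenation of the cis-disubstituted C5=C6 alkene, with rhodium chosen to avoid hydrogenolysis of the allylic C1–O bond, and no stereocentre is formed.

Step 10
Reactants: 14 saturated silyl ether
Product: 15 6-(dimethoxymethyl)-7-(hydroxymethyl)-8-(propan-2-yl)-1,3-dioxaspiro[4.5]decan-2-one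
Conditions: Bu4NF, AcOH (1:1), THF, 0 °C to rt
Reagents that add atoms: none
Why: Fluoride-induced desilylation of the primary silyl ether, buffered with acetic acid so that the alkoxide does not open the carbonate.

Step 11
Reactants: 15 primary alcohol
Product: 16 6-(dimethoxymethyl)-2-oxo-8-(propan-2-yl)-1,3-dioxaspiro[4.5]decane-7-carbaldehyde
Conditions: Dess–Martin periodinane, CH2Cl2, 0 °C to rt
Reagents that add atoms: none
Why: Dess–Martin oxidation should give the C3 aldehyde without epimerisation, since its equatorial position trans to both neighbours is the stable one.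

Step 12
Reactants: 16 C3 aldehyde
Product: 17 6-(dimethoxymethyl)-7-ethenyl-8-(propan-2-yl)-1,3-dioxaspiro[4.5]decan-2-one
Conditions: Ph3PCH3Br, KN(SiMe3)2, THF, −78 to 0 °C
Reagents that add atoms: methyltriphenylphosphonium bromide, C[P+](c1ccccc1)(c1ccccc1)c1ccccc1.[Br-]
Why: Wittig methylenation with the non-stabilised ylide at low temperature, where the aldehyde reacts far faster than the carbonate.

Step 13
Reactants: 17 vinyl carbonate
Product: 18 (1S,2S,3R,4R)-2-(dimethoxymethyl)-3-ethenyl-1-(hydroxymethyl)-4-(propan-2-yl)cyclohexan-1-ol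
Conditions: K2CO3, MeOH, 0 °C to rt; chromatography on Et3N-deactivated silica
Reagents that add atoms: none
Why: Base-catalysed transesterification of the cyclic carbonate with methanol frees the C1/C7 diol while the acetal and alkene are inert to base.

Step 14
Reactants: 19 3-methylbutanal; 20 but-3-en-2-one
Product: 21 (S)-5-oxo-2-(propan-2-yl)hexanal
Conditions: (S)-2-[methoxy(diphenyl)methyl]pyrrolidine (5 mol %), ethyl 3,4-dihydroxybenzoate (20 mol %), neat, 4 °C
Reagents that add atoms: none
Why: Enamine-catalysed Michael addition in which the E-enamine of 19 adds to 20 from the face away from the diphenyl(methoxy)methyl group, which should set the S centre.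

Step 15
Reactants: 21 (S)-5-oxo-2-(propan-2-yl)hexanal
Product: 22 (S)-4-(propan-2-yl)cyclohex-2-en-1-one ((S)-cryptone)
Conditions: LiOH (10 mol %), i-PrOH, rt
Reagents that add atoms: none
Why: Intramolecular aldol condensation (6-enolexo ring closure) under mild base gives the enone, and after closure the stereocentre is no longer α to a carbonyl.

Step 16
Reactants: 22 (S)-cryptone
Product: 24 (3S,4S)-3-ethenyl-4-(propan-2-yl)cyclohex-1-en-1-yl trifluoromethanesulfonate, via bromomagnesium enolate 23 (not isolated)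
Conditions: CH2=CHMgBr, CuBr·SMe2 (10 mol %), THF, −78 °C; then N-(5-chloropyridin-2-yl)bis(trifluoromethanesulfonyl)imide, −78 to 0 °C
Reagents that add atoms: vinylmagnesium bromide, C=C[Mg]Br; N-(5-chloropyridin-2-yl)bis(trifluoromethanesulfonyl)imide, O=S(=O)(N(c1ccc(Cl)cn1)S(=O)(=O)C(F)(F)F)C(F)(F)F
Why: Copper-catalysed conjugate addition of the vinyl Grignard reagent occurs anti to the neighbouring isopropyl group (trans product) and the regiodefined enolate is trapped on oxygen as the enol triflate.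

Step 17
Reactants: 24 enol triflate
Product: 25 (1S,6S)-6-(propan-2-yl)-3-{[(trifluoromethyl)sulfonyl]oxy}cyclohex-2-ene-1-carbaldehyde
Conditions: OsO4 (2 mol %), NaIO4, 2,6-lutidine, 1,4-dioxane/H2O (3:1), rt
Reagents that add atoms: sodium periodate, [Na+].[O-]I(=O)(=O)=O
Why: Lemieux–Johnson cleavage, in which OsO4 dihydroxylates the electron-rich monosubstituted alkene rather than the electron-poor enol triflate alkene and periodate cleaves the diol to the aldehyde.

Step 18
Reactants: 25 ring-B aldehyde; 26 (4-methoxyphenyl)methanol; 27 ethyl 2-(diethoxyphosphoryl)acrylate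
Product: 29 ethyl (2E)-2-{[(4-methoxybenzyl)oxy]methyl}-3-[(1R,6S)-6-(propan-2-yl)-3-{[(trifluoromethyl)sulfonyl]oxy}cyclohex-2-en-1-yl]prop-2-enoate (trans ring substituents as in 25; the C1' descriptor changes only through CIP priorities), via sodium phosphonate carbanion 28 (not isolated)
Conditions: 26, NaH, THF, 0 °C; 27 (slight excess), 0 °C; then 25, −78 to 0 °C
Reagents that add atoms: none
Why: Oxa-Michael addition of the alkoxide to the 2-phosphonoacrylate gives a stabilised phosphonate carbanion that undergoes Horner–Wadsworth–Emmons olefination, which with an α-substituted phosphonoacetate and an α-branched aldehyde should favour the E alkene (ester trans to ring B).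

Step 19
Reactants: 29 enol triflate acrylate
Product: 30 ethyl (2E)-3-[(1S,6S)-3-(hydroxymethyl)-6-(propan-2-yl)cyclohex-2-en-1-yl]-2-{[(4-methoxybenzyl)oxy]methyl}prop-2-enoate
Conditions: Bu3SnCH2OH, Pd(PPh3)4 (5 mol %), LiCl, 1,4-dioxane, 100 °C
Reagents that add atoms: (tributylstannyl)methanol, OC[Sn](CCCC)(CCCC)CCCC
Why: Stille coupling of the enol triflate with the hydroxymethylstannane, LiCl assisting transmetalation, installs the C3' hydroxymethyl group with the alkene position fixed by the triflate.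

Step 20
Reactants: 30 PMB ether
Product: 31 ethyl (2E)-2-(hydroxymethyl)-3-[(1S,6S)-3-(hydroxymethyl)-6-(propan-2-yl)cyclohex-2-en-1-yl]prop-2-enoate
Conditions: DDQ, CH2Cl2/pH 7 phosphate buffer (10:1), 0 °C
Reagents that add atoms: none
Why: Oxidative cleavage of the 4-methoxybenzyl ether by DDQ through the benzylic oxocarbenium ion, which water hydrolyses.

Step 21
Reactants: 31 diol ester
Product: 32 ethyl (2E)-2-{[(tert-butyldimethylsilyl)oxy]methyl}-3-[(1S,6S)-3-{[(tert-butyldimethylsilyl)oxy]methyl}-6-(propan-2-yl)cyclohex-2-en-1-yl]prop-2-enoate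
Conditions: TBSCl, imidazole, DMF, rt
Reagents that add atoms: tert-butyldimethylsilyl chloride, CC(C)(C)[Si](C)(C)Cl
Why: Imidazole-promoted silylation of both primary allylic alcohols.

Step 22
Reactants: 32 bis-silyl ester
Product: 33 (2E)-2-{[(tert-butyldimethylsilyl)oxy]methyl}-3-[(1S,6S)-3-{[(tert-butyldimethylsilyl)oxy]methyl}-6-(propan-2-yl)cyclohex-2-en-1-yl]prop-2-enoic acid
Conditions: LiOH, THF/MeOH/H2O, rt; then 1 M HCl to pH 4
Reagents that add atoms: lithium hydroxide, [Li+].[OH-]
Why: Saponification of the ethyl ester by hydroxide (acyl substitution), which the primary silyl ethers should withstand at room temperature.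

Step 23
Reactants: 18 ring-A diol; 33 ring-B acid
Product: 35 C7 ester of 18 with 33 (C1–OH free, C2 dimethyl acetal, C3 vinyl), via mixed anhydride 34 (not isolated)
Conditions: 33, 2,4,6-Cl3C6H2COCl, Et3N, THF, 0 °C; then 18, DMAP, toluene, rt
Reagents that add atoms: none
Why: Yamaguchi esterification, in which DMAP transfers the acyl group of the mixed anhydride to the primary C7–OH while the tertiary C1–OH is too hindered to react.

Step 24
Reactants: 35 acetal ester
Product: 36 the corresponding C2 aldehyde (C2–CHO, C3 vinyl, C7 ester, C1–OH)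
Conditions: pyridinium p-toluenesulfonate, THF/H2O (4:1), 45 °C
Reagents that add atoms: water, O
Why: Acid-catalysed hydrolysis of the dimethyl acetal through the oxocarbenium ion, and with C7–O acylated the only free hydroxyl (tertiary, on C1) cannot form a stable lactol.

Step 25
Reactants: 36 C2 aldehyde
Product: 37 the corresponding C2 carboxylic acid
Conditions: NaClO2, NaH2PO4, 2-methylbut-2-ene, t-BuOH/H2O, 0 °C to rt
Reagents that add atoms: sodium chlorite, [Na+].[O-]Cl=O
Why: Pinnick oxidation converts the aldehyde to the acid without touching alkenes or silyl ethers, the hypochlorous acid being scavenged by 2-methylbut-2-ene.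

Step 26
Reactants: 37 C2 carboxylic acid; 38 tert-butyl 2-(bromomethyl)acrylate
Product: 39 the 2-(tert-butoxycarbonyl)prop-2-en-1-yl ester of 37
Conditions: KHCO3, DMF, 0 °C to rt
Reagents that add atoms: none
Why: Alkylation of the carboxylate with the allylic bromide (SN2 or SN2', both give the same ester) under mild bicarbonate conditions.

Step 27
Reactants: 39 diene ester
Product: 40 tert-butyl ester, bis(tert-butyldimethylsilyl) ether of the target (seven-membered lactone closed)
Conditions: second-generation Hoveyda–Grubbs catalyst RuCl2(H2IMes)(=CH-C6H4-2-O-i-Pr) (10 mol %), toluene (2 mM), 80 °C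
Reagents that add atoms: none
Why: Ring-closing metathesis between the C3 vinyl group and the 1,1-disubstituted acrylate alkene releases ethene and closes the seven-membered lactone, in which the alkene can only be cis within the ring so that the ester ends trans to C3, while the trisubstituted alkenes of the ring-B half should not take part.

Step 28
Reactants: 40 protected target
Product: 42 target, (5aS,6R,9S,9aS)-9-hydroxy-9-[({(2E)-2-(hydroxymethyl)-3-[(1S,6S)-3-(hydroxymethyl)-6-(propan-2-yl)cyclohex-2-en-1-yl]prop-2-enoyl}oxy)methyl]-1-oxo-6-(propan-2-yl)-1,3,5a,6,7,8,9,9a-octahydro-2-benzoxepine-4-carboxylic acid, via trimethylsilyl ester 41 (not isolated)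
Conditions: Me3SiOTf, 2,6-lutidine, CH2Cl2, 0 °C; then HF·pyridine, pyridine, THF, 0 °C to rt
Reagents that add atoms: none
Why: Silyl triflate with 2,6-lutidine converts the tert-butyl ester into the silyl ester with loss of isobutene under non-protic conditions and buffered HF then cleaves all Si–O bonds, a sequence chosen because the product is expected to tolerate neither strong acid nor base.

**Compound list**

1 | 3-methylbut-1-yne | CC(C)C#C | starting material
2 | [(E)-3-methylbut-1-en-1-yl]zirconocene chloride | CC(C)/C=C/[Zr](Cl)(C1C=CC=C1)C1C=CC=C1 | intermediate (not isolated)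
3 | (E)-1-iodo-3-methylbut-1-ene | CC(C)/C=C/I | intermediate
4 | prop-2-yn-1-ol | C#CCO | starting material
5 | (E)-6-methylhept-4-en-2-yn-1-ol | CC(C)/C=C/C#CCO | intermediate
6 | di-tert-butyl dicarbonate | CC(C)(C)OC(=O)OC(=O)OC(C)(C)C | starting material
7 | tert-butyl (E)-6-methylhept-4-en-2-yn-1-yl carbonate | CC(C)/C=C/C#CCOC(=O)OC(C)(C)C | intermediate
8 | (Z)-4-[(E)-4-methylpent-2-en-1-ylidene]-1,3-dioxolan-2-one | CC(C)/C=C/C=C1\OC(=O)OC1 | intermediate
9 | (Z)-but-2-ene-1,4-diol | OC/C=C\CO | starting material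
10 | (Z)-4-[(tert-butyldimethylsilyl)oxy]but-2-en-1-ol | OC/C=C\CO[Si](C)(C)C(C)(C)C | intermediate
11 | (E)-4-[(tert-butyldimethylsilyl)oxy]but-2-enal | O=C/C=C/CO[Si](C)(C)C(C)(C)C | intermediate
12 | (5S,6S,7R,8S)-7-{[(tert-butyldimethylsilyl)oxy]methyl}-2-oxo-8-(propan-2-yl)-1,3-dioxaspiro[4.5]dec-9-ene-6-carbaldehyde | CC(C)[C@H]1C=C[C@@]2(COC(=O)O2)[C@@H](C=O)[C@@H]1CO[Si](C)(C)C(C)(C)C | intermediate
13 | dimethyl acetal of 12 | CC(C)[C@H]1C=C[C@@]2(COC(=O)O2)[C@@H](C(OC)OC)[C@@H]1CO[Si](C)(C)C(C)(C)C | intermediate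
14 | C5–C6 saturated acetal | CC(C)[C@H]1CC[C@@]2(COC(=O)O2)[C@@H](C(OC)OC)[C@@H]1CO[Si](C)(C)C(C)(C)C | intermediate
15 | C3 hydroxymethyl acetal carbonate | CC(C)[C@H]1CC[C@@]2(COC(=O)O2)[C@@H](C(OC)OC)[C@@H]1CO | intermediate
16 | C3 aldehyde acetal carbonate | CC(C)[C@H]1CC[C@@]2(COC(=O)O2)[C@@H](C(OC)OC)[C@@H]1C=O | intermediate
17 | C3 vinyl acetal carbonate | CC(C)[C@H]1CC[C@@]2(COC(=O)O2)[C@@H](C(OC)OC)[C@@H]1C=C | intermediate
18 | (1S,2S,3R,4R)-2-(dimethoxymethyl)-3-ethenyl-1-(hydroxymethyl)-4-(propan-2-yl)cyclohexan-1-ol | CC(C)[C@H]1CC[C@@](O)(CO)[C@@H](C(OC)OC)[C@@H]1C=C | intermediate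
19 | 3-methylbutanal | CC(C)CC=O | starting material
20 | but-3-en-2-one | CC(=O)C=C | starting material
21 | (S)-5-oxo-2-(propan-2-yl)hexanal | CC(C)[C@@H](C=O)CCC(C)=O | intermediate
22 | (S)-4-(propan-2-yl)cyclohex-2-en-1-one | CC(C)[C@@H]1CCC(=O)C=C1 | intermediate
23 | bromomagnesium (3S,4S)-3-ethenyl-4-(propan-2-yl)cyclohex-1-en-1-olate | C=C[C@@H]1C=C(O[Mg]Br)CC[C@H]1C(C)C | intermediate (not isolated)
24 | (3S,4S)-3-ethenyl-4-(propan-2-yl)cyclohex-1-en-1-yl trifluoromethanesulfonate | C=C[C@@H]1C=C(OS(=O)(=O)C(F)(F)F)CC[C@H]1C(C)C | intermediate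
25 | (1S,6S)-6-(propan-2-yl)-3-{[(trifluoromethyl)sulfonyl]oxy}cyclohex-2-ene-1-carbaldehyde | O=C[C@@H]1C=C(OS(=O)(=O)C(F)(F)F)CC[C@H]1C(C)C | intermediate
26 | (4-methoxyphenyl)methanol | COc1ccc(CO)cc1 | starting material
27 | ethyl 2-(diethoxyphosphoryl)acrylate | C=C(C(=O)OCC)P(=O)(OCC)OCC | starting material
28 | sodium carbanion of ethyl 2-(diethoxyphosphoryl)-3-[(4-methoxybenzyl)oxy]propanoate | CCOC(=O)[C-](COCc1ccc(OC)cc1)P(=O)(OCC)OCC.[Na+] | intermediate (not isolated)
29 | ethyl (2E)-2-{[(4-methoxybenzyl)oxy]methyl}-3-[(1R,6S)-6-(propan-2-yl)-3-{[(trifluoromethyl)sulfonyl]oxy}cyclohex-2-en-1-yl]prop-2-enoate | CCOC(=O)/C(COCc1ccc(OC)cc1)=C/[C@@H]1C=C(OS(=O)(=O)C(F)(F)F)CC[C@H]1C(C)C | intermediate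
30 | ethyl (2E)-3-[(1S,6S)-3-(hydroxymethyl)-6-(propan-2-yl)cyclohex-2-en-1-yl]-2-{[(4-methoxybenzyl)oxy]methyl}prop-2-enoate | CCOC(=O)/C(COCc1ccc(OC)cc1)=C/[C@@H]1C=C(CO)CC[C@H]1C(C)C | intermediate
31 | ethyl (2E)-2-(hydroxymethyl)-3-[(1S,6S)-3-(hydroxymethyl)-6-(propan-2-yl)cyclohex-2-en-1-yl]prop-2-enoate | CCOC(=O)/C(CO)=C/[C@@H]1C=C(CO)CC[C@H]1C(C)C | intermediate
32 | bis(tert-butyldimethylsilyl) ether of 31 | CCOC(=O)/C(CO[Si](C)(C)C(C)(C)C)=C/[C@@H]1C=C(CO[Si](C)(C)C(C)(C)C)CC[C@H]1C(C)C | intermediate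
33 | (2E)-2-{[(tert-butyldimethylsilyl)oxy]methyl}-3-[(1S,6S)-3-{[(tert-butyldimethylsilyl)oxy]methyl}-6-(propan-2-yl)cyclohex-2-en-1-yl]prop-2-enoic acid | OC(=O)/C(CO[Si](C)(C)C(C)(C)C)=C/[C@@H]1C=C(CO[Si](C)(C)C(C)(C)C)CC[C@H]1C(C)C | intermediate
34 | mixed anhydride of 33 with 2,4,6-trichlorobenzoic acid | O=C(OC(=O)c1c(Cl)cc(Cl)cc1Cl)/C(CO[Si](C)(C)C(C)(C)C)=C/[C@@H]1C=C(CO[Si](C)(C)C(C)(C)C)CC[C@H]1C(C)C | intermediate (not isolated)
35 | C7 ester of 18 with 33 (C2 dimethyl acetal, C3 vinyl) | CC(C)[C@H]1CC[C@@](O)(COC(=O)/C(CO[Si](C)(C)C(C)(C)C)=C/[C@@H]2C=C(CO[Si](C)(C)C(C)(C)C)CC[C@H]2C(C)C)[C@@H](C(OC)OC)[C@@H]1C=C | intermediate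
36 | C2 aldehyde from 35 | CC(C)[C@H]1CC[C@@](O)(COC(=O)/C(CO[Si](C)(C)C(C)(C)C)=C/[C@@H]2C=C(CO[Si](C)(C)C(C)(C)C)CC[C@H]2C(C)C)[C@@H](C=O)[C@@H]1C=C | intermediate
37 | C2 carboxylic acid from 36 | CC(C)[C@H]1CC[C@@](O)(COC(=O)/C(CO[Si](C)(C)C(C)(C)C)=C/[C@@H]2C=C(CO[Si](C)(C)C(C)(C)C)CC[C@H]2C(C)C)[C@@H](C(=O)O)[C@@H]1C=C | intermediate
38 | tert-butyl 2-(bromomethyl)acrylate | C=C(CBr)C(=O)OC(C)(C)C | starting material
39 | 2-(tert-butoxycarbonyl)prop-2-en-1-yl ester of 37 | CC(C)[C@H]1CC[C@@](O)(COC(=O)/C(CO[Si](C)(C)C(C)(C)C)=C/[C@@H]2C=C(CO[Si](C)(C)C(C)(C)C)CC[C@H]2C(C)C)[C@@H](C(=O)OCC(=C)C(=O)OC(C)(C)C)[C@@H]1C=C | intermediate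
40 | tert-butyl ester, bis(tert-butyldimethylsilyl) ether of the target | CC(C)[C@H]1CC[C@@](O)(COC(=O)/C(CO[Si](C)(C)C(C)(C)C)=C/[C@@H]2C=C(CO[Si](C)(C)C(C)(C)C)CC[C@H]2C(C)C)[C@H]2C(=O)OCC(C(=O)OC(C)(C)C)=C[C@H]12 | intermediate
41 | trimethylsilyl ester, C1 trimethylsilyl ether, bis(tert-butyldimethylsilyl) ether of the target | CC(C)[C@H]1CC[C@@](O[Si](C)(C)C)(COC(=O)/C(CO[Si](C)(C)C(C)(C)C)=C/[C@@H]2C=C(CO[Si](C)(C)C(C)(C)C)CC[C@H]2C(C)C)[C@H]2C(=O)OCC(C(=O)O[Si](C)(C)C)=C[C@H]12 | intermediate (not isolated)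
42 | target (CNP0361406.8) | CC(C)[C@H]1CC[C@@](O)(COC(=O)/C(=C/[C@@H]2C=C(CO)CC[C@H]2C(C)C)CO)[C@H]2C(=O)OCC(C(=O)O)=C[C@H]12 | target

**Totals**

Total step count: 28. Longest linear sequence: 17 steps (1–4, 7–13, 23–28); the ring-B branch (14–22) joins at step 23.

**Steps most likely to fail**

1. Step 7 (proposed new method). The hindered, acid-sensitive diene may add too slowly to the iminium ion, so that diene hydrolysis, loss of regiocontrol or erosion of endo and facial selectivity take over. The fallback sets out from 11 and 8, comes back at 12 and uses known auxiliary chemistry. Enal 11 would be oxidised (NaClO2, NaH2PO4, 2-methylbut-2-ene) to (E)-4-[(tert-butyldimethylsilyl)oxy]but-2-enoic acid F1, which is N-acylated onto (R)-4-benzyloxazolidin-2-one (pivaloyl chloride, Et3N, LiCl) to give (R)-4-benzyl-3-{(E)-4-[(tert-butyldimethylsilyl)oxy]but-2-enoyl}oxazolidin-2-one F2. An Et2AlCl-promoted, auxiliary-controlled Diels–Alder reaction of F2 with 8 (CH2Cl2, −78 °C; chelated s-cis imide, diene endo and anti to the benzyl group, which for the R auxiliary is the face needed) should give the cycloadduct imide F3. LiSEt exchanges the auxiliary for the S-ethyl thioester F4, and i-Bu2AlH at −78 °C reduces it to aldehyde 12.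

2. Step 27. Ring closure onto the electron-poor 1,1-disubstituted alkene may be slower than intermolecular metathesis of the C3 vinyl group or catalyst decay. The fallback sets out from 16 and comes back at 40; it builds the acrylate first and closes the lactone at the C–O bond. Aldehyde 16 would be olefinated as in step 18, but with tert-butyl 2-(diethoxyphosphoryl)acrylate, 26 and NaH (sodium carbanion of tert-butyl 2-(diethoxyphosphoryl)-3-[(4-methoxybenzyl)oxy]propanoate F5), to give the C3 (E)-acrylate F6. K2CO3/MeOH opens the carbonate to the diol acrylate F7. Yamaguchi esterification with 33 gives the C7 ester F8. Pyridinium p-toluenesulfonate in aqueous THF gives the C2 aldehyde F9, and Pinnick oxidation gives the C2 acid F10. DDQ removes the 4-methoxybenzyl group to give the hydroxy acid F11. Mitsunobu lactonisation (PPh3, diisopropyl azodicarboxylate, toluene, high dilution), in which the C2 carboxylate displaces the activated allylic alcohol, then gives 40.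

3. Step 18. The β,γ-unsaturated aldehyde may epimerise or move its double bond into conjugation under the basic conditions, and E/Z control of the olefination may be poor. The fallback sets out from 25 and comes back at 31. [1-(Ethoxycarbonyl)vinyl]diisobutylaluminium F12 (from ethyl propiolate, i-Bu2AlH and N-methylmorpholine N-oxide) would add to 25 to give the Morita–Baylis–Hillman-type allylic alcohol F13 (both carbinol epimers are used). Acetylation (Ac2O, DMAP) gives the acetate F14. DABCO-catalysed allylic transposition (two SN2' steps) gives the thermodynamically preferred (E)-2-(acetoxymethyl) enoate F15. Stille hydroxymethylation as in step 19 gives the hydroxymethyl acetate F16, and K2CO3/EtOH removes the acetate to return diol 31.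

**Further compounds**

F1 | step 7 | (E)-4-[(tert-butyldimethylsilyl)oxy]but-2-enoic acid | OC(=O)/C=C/CO[Si](C)(C)C(C)(C)C
F2 | step 7 | (R)-4-benzyl-3-{(E)-4-[(tert-butyldimethylsilyl)oxy]but-2-enoyl}oxazolidin-2-one | O=C(/C=C/CO[Si](C)(C)C(C)(C)C)N1[C@H](Cc2ccccc2)COC1=O
F3 | step 7 | cycloadduct imide (ring A as in 12 with C2–C(=O)–oxazolidinone) | CC(C)[C@H]1C=C[C@@]2(COC(=O)O2)[C@@H](C(=O)N2[C@H](Cc3ccccc3)COC2=O)[C@@H]1CO[Si](C)(C)C(C)(C)C
F4 | step 7 | S-ethyl thioester (ring A as in 12 with C2–C(=O)SEt) | CC(C)[C@H]1C=C[C@@]2(COC(=O)O2)[C@@H](C(=O)SCC)[C@@H]1CO[Si](C)(C)C(C)(C)C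
F5 | step 27 | sodium carbanion of tert-butyl 2-(diethoxyphosphoryl)-3-[(4-methoxybenzyl)oxy]propanoate | CC(C)(C)OC(=O)[C-](COCc1ccc(OC)cc1)P(=O)(OCC)OCC.[Na+]
F6 | step 27 | C3 (E)-acrylate carbonate (tert-butyl ester, PMB ether, C2 acetal) | CC(C)[C@H]1CC[C@@]2(COC(=O)O2)[C@@H](C(OC)OC)[C@@H]1/C=C(\COCc1ccc(OC)cc1)C(=O)OC(C)(C)C
F7 | step 27 | diol acrylate | CC(C)[C@H]1CC[C@@](O)(CO)[C@@H](C(OC)OC)[C@@H]1/C=C(\COCc1ccc(OC)cc1)C(=O)OC(C)(C)C
F8 | step 27 | C7 ester of F7 with 33 | CC(C)[C@H]1CC[C@@](O)(COC(=O)/C(CO[Si](C)(C)C(C)(C)C)=C/[C@@H]2C=C(CO[Si](C)(C)C(C)(C)C)CC[C@H]2C(C)C)[C@@H](C(OC)OC)[C@@H]1/C=C(\COCc1ccc(OC)cc1)C(=O)OC(C)(C)C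
F9 | step 27 | C2 aldehyde from F8 | CC(C)[C@H]1CC[C@@](O)(COC(=O)/C(CO[Si](C)(C)C(C)(C)C)=C/[C@@H]2C=C(CO[Si](C)(C)C(C)(C)C)CC[C@H]2C(C)C)[C@@H](C=O)[C@@H]1/C=C(\COCc1ccc(OC)cc1)C(=O)OC(C)(C)C
F10 | step 27 | C2 acid from F9 | CC(C)[C@H]1CC[C@@](O)(COC(=O)/C(CO[Si](C)(C)C(C)(C)C)=C/[C@@H]2C=C(CO[Si](C)(C)C(C)(C)C)CC[C@H]2C(C)C)[C@@H](C(=O)O)[C@@H]1/C=C(\COCc1ccc(OC)cc1)C(=O)OC(C)(C)C
F11 | step 27 | hydroxy acid (seco acid of 40) | CC(C)[C@H]1CC[C@@](O)(COC(=O)/C(CO[Si](C)(C)C(C)(C)C)=C/[C@@H]2C=C(CO[Si](C)(C)C(C)(C)C)CC[C@H]2C(C)C)[C@@H](C(=O)O)[C@@H]1/C=C(\CO)C(=O)OC(C)(C)C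
F12 | step 18 | [1-(ethoxycarbonyl)vinyl]diisobutylaluminium | CCOC(=O)C(=C)[Al](CC(C)C)CC(C)C
F13 | step 18 | ethyl 2-{hydroxy[(1S,6S)-6-(propan-2-yl)-3-(triflyloxy)cyclohex-2-en-1-yl]methyl}acrylate | CCOC(=O)C(=C)C(O)[C@@H]1C=C(OS(=O)(=O)C(F)(F)F)CC[C@H]1C(C)C
F14 | step 18 | acetate of F13 | CCOC(=O)C(=C)C(OC(C)=O)[C@@H]1C=C(OS(=O)(=O)C(F)(F)F)CC[C@H]1C(C)C
F15 | step 18 | ethyl (2E)-2-(acetoxymethyl)-3-[6-(propan-2-yl)-3-(triflyloxy)cyclohex-2-en-1-yl]prop-2-enoate | CCOC(=O)/C(COC(C)=O)=C/[C@@H]1C=C(OS(=O)(=O)C(F)(F)F)CC[C@H]1C(C)C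
F16 | step 18 | ethyl (2E)-2-(acetoxymethyl)-3-[(1S,6S)-3-(hydroxymethyl)-6-(propan-2-yl)cyclohex-2-en-1-yl]prop-2-enoate | CCOC(=O)/C(COC(C)=O)=C/[C@@H]1C=C(CO)CC[C@H]1C(C)C
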